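## Analysis of the target

The target 15 is a 2,3-dihydroflavonol. Ring A (C4a to C8a) is a phloroglucinol ring with free hydroxyls at C5 and C7 and a prenyl group at C8. Ring C holds O1, C2, C3 and the C4 ketone. Ring B, on C2, is a 4-methoxyphenyl group with a second prenyl group ortho to the methoxy group.

The only stereocentres are C2 and C3, both R, which places the aryl group and the hydroxyl trans and both equatorial on the half-chair of ring C; this is the more stable arrangement. Both centres are labile. C3 is alpha to the ketone. C2 is a benzylic ether carbon that base opens by beta-elimination to the chalcone and that acid can ionise with the help of the 4-methoxy group, so the pair must be set late and then left alone.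

The two trisubstituted alkenes exclude peracids, osmium reagents, hydrogenation and hot protic acid, which would cyclise the C8 prenyl group onto a neighbouring oxygen. The phloroglucinol ring is readily attacked by electrophiles and oxidants. The regiochemical difficulty is that the C8 prenyl group sits next to the ring oxygen O1 and not next to the chelated 5-hydroxyl, so the two ortho oxygens of an acylphloroglucinol must be told apart before ring C is closed.

The route rests on the polarity of the C2–C3 bond. C2 carries O1 and an electron-rich aryl group, is at the aldehyde oxidation level and readily becomes an oxocarbenium carbon. C3, the hydroxylated carbon next to the C4 ketone, is the nucleophilic carbon of an enediol. Both partners can be released from a single acetal.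

## Retrosynthetic reasoning

**15 to 14.** The last bonds cut are the two O–Si bonds at O5 and O7. The phenols must be masked during ring closure: a free O5 could take over the acetal from O1 and turn the 8-prenyl into the 6-prenyl series, and a free phloroglucinol ring would be attacked at C6 by the cation. Silyl ethers are chosen because buffered fluoride is the one deprotection that spares two prenyl groups, an acid-labile benzylic ether and a base-labile hydroxy ketone.

**14 to 12.** The C2–C3 bond is cut and C2 is re-joined to the oxygen on C3, which gives the racemic seven-membered acetal 12. This is the only bond of ring C whose two ends have matched natural polarity. Cutting O1–C2, O1–C8a or C4–C4a leads to open-chain precursors that must already carry the stereocentres. Here the precursor has one stereocentre, the acetal carbon, and it is lost on ionisation. The gain is the C–C bond, ring C and both stereocentres in one isomerisation without by-products, and the choice of O1 is stored in the acetal. The forward reaction has to open the acetal to the aryloxycarbenium enediol 13, close C3 onto C2 and control the face of attack with a chiral counter-anion. It is not required, and not expected, that the acid opens 12 first at the aliphatic oxygen. The chelated phenol is the better leaving group, but opening at O1 can only close back to 12, so product formation drains the less populated channel that leads to 13.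

**12 to 10 and 5.** The two acetal C–O bonds are cut, giving the diol 10 (phenol plus primary alcohol) and ring B at the aldehyde oxidation level as its dimethyl acetal 5. This divides the molecule into its ring A and ring B halves at the last step before the key step. The forward reaction is an exchange of two methoxy groups under weak acid.

**10 to 8.** The C–O bond at the primary carbon is cut, leading back to the methyl ketone 8. The forward step oxidises the enolate 9, because any oxidant that attacks neutral alkenes would also attack the prenyl group.

**8 to 7, and 7 to 6 and 3.** The O–Si bonds of 8 are cut to the triol 7; the forward silylation is where the oxygen next to the prenyl group is singled out as the future O1. The ring–prenyl bond of 7 is then cut to 6 and 3. The two free ring positions of 6 are equivalent, so the alkylation raises no regiochemical question.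

**5 to 2 and 3, and 2 to 1.** The aryl–CH2 bond is cut, giving the aryl bromide 2 (through its magnesium derivative 4) and 3. The bromine of the commercial aldehyde 1 marks the position of the prenyl group, which a direct alkylation of a phenol would not fix, and the methyl ether is already in place. Acetal 2 comes from 1 by protecting the aldehyde in the form that step 6 needs.

## Alternatives that were turned down

**Alternative 1:** The cut is C3–C4. The precursor A2 carries an acyl triethylsilane on ring A and, on O1, a 2-aryl-2-aryloxyacetaldehyde whose stereocentre (the future C2) is meant to racemise. In the forward step a chiral lithium phosphite of the TADDOL type adds to the acylsilane, a Brook rearrangement unmasks the acyl anion equivalent, this adds to the aldehyde, and silyl transfer with loss of phosphite gives A1.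

- For it: ring C and both stereocentres form in one catalytic step, O3 emerges protected, no strong acid comes near the prenyl groups, and the intermolecular parent reaction is established and enantioselective. On precedent it stands on firmer ground than the ring contraction chosen here.
- Against it: the acylsilane of A2 is flanked by two ortho oxygens on a hexasubstituted ring, so phosphite addition should be slow. The aldehyde is prone to self-condensation. The dynamic resolution needs enolisation of the aldehyde to outrun cyclisation while the same base must not epimerise A1. Making A2 needs O-alkylation of a hindered, chelated phenol with a secondary benzylic electrophile plus a separate acylsilane synthesis, and the end game needs acid to remove the methoxymethyl groups next to the prenyl groups.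
- Comparison: the chosen route offers a precursor, 12, that is assembled from three commercial compounds in six steps, has no configurational liability and ends with a fluoride deprotection.

**Alternative 2:** The cut is O1–C8a. The precursor A4 is an open-chain aryl bromide with a free benzylic hydroxyl and two silyl ethers. CuI (monovalent copper), 3,4,7,8-tetramethyl-1,10-phenanthroline and Cs2CO3 join that hydroxyl to the ring and give the flavan-3,4-diol derivative A3.

- For it: the closure touches no stereocentre, so C2 and C3 are made by open-chain chemistry and carried through; this is more secure for configuration than any closure that creates them. The ring A pattern is fixed by the bromide, so no two phenols need to be told apart, and the coupling is a known reaction class. On these two points it is stronger than the chosen route.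
- Against it: the bromide is doubly ortho-substituted on an electron-rich ring and the nucleophile is a hindered secondary benzylic alkoxide at high temperature with carbonate, so elimination competes. C4 is carried as an alcohol, so a third stereocentre is made only to be oxidised away, and the two like silyl ethers of A3 must be distinguished before that oxidation. The triol cannot be made by dihydroxylation once the prenyl groups are present. At least three redox and deprotection steps follow the key step.
- Comparison: the chosen route keeps C4 at the ketone level throughout, sets only the two stereocentres that the target has, and is far shorter.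

**Alternative 3:** The cut is C4a–C5, so ring A is built last on a finished, stereodefined ring C. The precursor A6 is a dihydropyranone with a prenylated beta-keto ester side chain. Mg(OCH3)2 is meant to form the extended enolate by deprotonation at C8; it attacks the ester through C4a, methanol is lost and enolisation aromatises ring A to give A5.

- For it: the prenyl position is part of the carbon chain, so there is no regiochemical question at all, and the ring A phenols appear free. On both points it is stronger than the chosen route. The stereocentres could be set on a small pyranone by established catalysis.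
- Against it: the most acidic protons of A6 are those between the ketone and the ester; their removal turns the ester into part of an enolate and shuts off the electrophile. The same base can enolise C3 and expel O1 from C2, which destroys C2. A6 is a sensitive polycarbonyl compound that is long to prepare.
- Comparison: the chosen route exposes C2 and C3 only to a catalytic acid at low temperature and to buffered fluoride, and pays for its regiocontrol with one selective silylation.

Key step: step 7

Assumption: the sense of induction of the chiral acid in step 7 cannot be derived from first principles. The enantiomer of the acid that delivers the (2R,3R) product is fixed in a first trial, and the aryl wings of the catalyst are to be screened.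

## Route

Step 1
Reactants: 1 3-bromo-4-methoxybenzaldehyde
Product: 2 2-bromo-4-(dimethoxymethyl)-1-methoxybenzene
Conditions: HC(OMe)3, MeOH, p-TsOH·H2O (1 mol %), rt; Et3N quench
Reagents that add atoms: trimethyl orthoformate, COC(OC)OC; methanol, CO
Why: Acid-catalysed acetalisation driven by the orthoformate as water scavenger; the acetal masks the aldehyde for the organomagnesium step and is already the activated form needed for the transacetalisation in step 6.

Step 2
Reactants: 2 2-bromo-4-(dimethoxymethyl)-1-methoxybenzene; 3 prenyl bromide
Product: 5 4-(dimethoxymethyl)-1-methoxy-2-(3-methylbut-2-en-1-yl)benzene, via arylmagnesium bromide 4 (not isolated)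
Conditions: Mg turnings, THF, 40–60 °C; then Li2CuCl4 (3 mol %, divalent copper), 3, THF, −20 → 0 °C; NH4Cl/NH3 buffer (pH 8–9)
Reagents that add atoms: none
Why: Magnesium insertion tolerates the acetal, and the copper-catalysed coupling of the aryl Grignard reagent with the primary allylic bromide should occur at the unhindered CH2 terminus, because attack at the other terminus would build a quaternary benzylic carbon. The bromine of 1 fixes the position of the prenyl group, and the basic work-up preserves the acid-labile acetal.

Step 3
Reactants: 6 2',4',6'-trihydroxyacetophenone; 3 prenyl bromide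
Product: 7 1-[2,4,6-trihydroxy-3-(3-methylbut-2-en-1-yl)phenyl]ethanone
Conditions: 3 (1.0 equiv), 10% aq. KOH, 0 °C → rt; cold 1 M HCl to pH 4–5
Reagents that add atoms: none
Why: C-alkylation of an ambident phloroglucinol phenoxide; in water the oxygens are solvated and the allylic bromide is taken up by ring carbon, and the two free ring positions of 6 are equivalent, so mono-alkylation can give only 7. One equivalent of 3 limits double alkylation, and O-prenyl and bis-prenyl by-products are removed by chromatography.

Step 4
Reactants: 7 1-[2,4,6-trihydroxy-3-(3-methylbut-2-en-1-yl)phenyl]ethanone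
Product: 8 1-[4,6-bis(tert-butyldimethylsilyloxy)-2-hydroxy-3-(3-methylbut-2-en-1-yl)phenyl]ethanone
Conditions: TBSCl (2.1 equiv), imidazole (4.5 equiv), DMF, −10 → 0 °C
Reagents that add atoms: tert-butyldimethylsilyl chloride, CC(C)(C)[Si](C)(C)Cl
Why: Phenols are silylated in order of accessibility: first the para hydroxyl, which is not chelated, then the ortho hydroxyl that has a ring hydrogen as neighbour. The remaining ortho hydroxyl lies between the acetyl and prenyl groups and is pressed by the prenyl group into the hydrogen bond with the carbonyl, so it should stay free; this makes the oxygen next to the prenyl group the future O1. The site is to be confirmed by NOE contacts from the lone ring proton to both silyl groups.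

Step 5
Reactants: 8 1-[4,6-bis(tert-butyldimethylsilyloxy)-2-hydroxy-3-(3-methylbut-2-en-1-yl)phenyl]ethanone
Product: 10 1-[4,6-bis(tert-butyldimethylsilyloxy)-2-hydroxy-3-(3-methylbut-2-en-1-yl)phenyl]-2-hydroxyethanone, via disodium phenoxide enolate 9 (not isolated)
Conditions: NaHMDS (2.2 equiv), THF, −78 °C; then 2-(phenylsulfonyl)-3-phenyloxaziridine (1.2 equiv), −78 °C; sat. aq. NH4Cl, −78 °C → rt
Reagents that add atoms: 2-(phenylsulfonyl)-3-phenyloxaziridine, O=S(=O)(c1ccccc1)N1OC1c1ccccc1
Why: Hydroxylation of a ketone enolate by an N-sulfonyloxaziridine; the methyl group is the only enolisable position, and the sodium chelate between the phenoxide and enolate oxygens keeps the enolate oxygen turned away from the C6 silyl ether, so no silyl transfer is expected. The oxaziridine gives oxygen only to the enolate carbon and leaves the trisubstituted alkene and the electron-rich ring alone, which a peracid would not.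

Step 6
Reactants: 10 1-[4,6-bis(tert-butyldimethylsilyloxy)-2-hydroxy-3-(3-methylbut-2-en-1-yl)phenyl]-2-hydroxyethanone; 5 4-(dimethoxymethyl)-1-methoxy-2-(3-methylbut-2-en-1-yl)benzene
Product: 12 rac-6,8-bis(tert-butyldimethylsilyloxy)-2-[4-methoxy-3-(3-methylbut-2-en-1-yl)phenyl]-9-(3-methylbut-2-en-1-yl)-4H-1,3-benzodioxepin-5-one, via open mixed methyl acetal 11 (not isolated)
Conditions: 5 (1.3 equiv), PPTS (10 mol %), toluene, 5 Å MS, 50 °C, slight vacuum; Et3N quench; Et3N-deactivated silica
Reagents that add atoms: none
Why: Acid-catalysed transacetalisation; the primary hydroxyl exchanges first to give 11, then the phenol closes the seven-membered ring at the 4-methoxyaryl-stabilised oxocarbenium ion, and removal of methanol by sieves and slight vacuum pulls the equilibrium over. The weak acid does not touch prenyl groups or aryl silyl ethers, and the acetal carbon forms as a racemate, which does not matter because it becomes planar in step 7.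

Step 7
Reactants: 12 rac-6,8-bis(tert-butyldimethylsilyloxy)-2-[4-methoxy-3-(3-methylbut-2-en-1-yl)phenyl]-9-(3-methylbut-2-en-1-yl)-4H-1,3-benzodioxepin-5-one
Product: 14 (2R,3R)-5,7-bis(tert-butyldimethylsilyloxy)-3-hydroxy-2-[4-methoxy-3-(3-methylbut-2-en-1-yl)phenyl]-8-(3-methylbut-2-en-1-yl)-2,3-dihydro-4H-chromen-4-one, via ring-opened aryloxycarbenium enediol 13 (not isolated)
Conditions: IDPi acid (imidodiphosphorimidate from two 3,3'-diaryl-BINOL units of like configuration, N-SO2CF3 groups; 5 mol %; catalyst enantiomer chosen to give 14), CHCl3, 5 Å MS, −20 °C; Et3N quench at −20 °C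
Reagents that add atoms: none
Why: Proposed new method: the confined strong acid protonates acetal 12; opening at the aryl oxygen is expected to be the faster event but can only close back to 12, whereas opening at the aliphatic oxygen (from the keto form or, as in a Petasis–Ferrier rearrangement, from the enol tautomer with an enolic leaving group) gives the 4-methoxyaryl-stabilised aryloxycarbenium ion 13, whose side chain is the enediol of the released alpha-hydroxy ketone, so the productive channel drains the pre-equilibrium. The enediol carbon C3 then attacks C2, forming the C2–C3 bond and the C4 ketone irreversibly, while attack through either enediol oxygen only returns acetal isomers. The closest known reaction types are the Petasis–Ferrier rearrangement of cyclic enol acetals to tetrahydropyranones, its chiral-phosphoric-acid-catalysed aza variant, and additions of enol nucleophiles to oxocarbenium ions under imidodiphosphorimidate catalysis; new here are the keto acetal, the contraction from a seven- to a six-membered ring and the aryloxycarbenium ion. Ring C closes 6-endo-trig at the oxocarbenium (O1=C2 lies in the new ring) and enol-endo at the nucleophile (C3=C4 lies in the ring), with the three pi bonds O1=C2, C8a=C4a and C4=C3 arranged as in an oxa-6-pi closure. C2 is set by the chiral counter-anion, which holds the enediol by hydrogen bonds and leaves one face of the planar cation open; both enantiomers of 12 give the same ion pair, so the racemate converges on one product. C3 is set relative to C2 by the half-chair transition state with aryl and hydroxyl equatorial, and because C3 remains epimerisable through the enediol under the acid, it is corrected to the trans (2R,3R) isomer. The step needs site selectivity (only O1 is in the acetal and O5 is silylated, so the prenyl group must end at C8), carbon over oxygen attack (secured by the irreversibility of C–C bond formation) and face selectivity (catalyst); the silyl ethers also damp Friedel–Crafts attack at C6.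

Step 8
Reactants: 14 (2R,3R)-5,7-bis(tert-butyldimethylsilyloxy)-3-hydroxy-2-[4-methoxy-3-(3-methylbut-2-en-1-yl)phenyl]-8-(3-methylbut-2-en-1-yl)-2,3-dihydro-4H-chromen-4-one
Product: 15 (2R,3R)-3,5,7-trihydroxy-2-[4-methoxy-3-(3-methylbut-2-en-1-yl)phenyl]-8-(3-methylbut-2-en-1-yl)-2,3-dihydro-4H-chromen-4-one
Conditions: TBAF (2.2 equiv), AcOH (2.4 equiv), THF, 0 °C; pH 7 phosphate buffer
Reagents that add atoms: none
Why: Fluoride cleavage of aryl silyl ethers, which are far more labile than alkyl ones; acetic acid keeps the phenoxides protonated, so the 3-hydroxy-4-ketone should be neither epimerised, nor opened to the chalcone, nor oxidised to the flavonol. C2, C3 and both prenyl groups are not touched.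

## Compound list

1 | 3-bromo-4-methoxybenzaldehyde | COc1ccc(C=O)cc1Br | starting material
2 | 2-bromo-4-(dimethoxymethyl)-1-methoxybenzene | COc1ccc(C(OC)OC)cc1Br | intermediate
3 | prenyl bromide (1-bromo-3-methylbut-2-ene) | CC(C)=CCBr | starting material
4 | [5-(dimethoxymethyl)-2-methoxyphenyl]magnesium bromide | COc1ccc(C(OC)OC)cc1[Mg]Br | intermediate
5 | 4-(dimethoxymethyl)-1-methoxy-2-(3-methylbut-2-en-1-yl)benzene | COc1ccc(C(OC)OC)cc1CC=C(C)C | intermediate
6 | 2',4',6'-trihydroxyacetophenone | CC(=O)c1c(O)cc(O)cc1O | starting material
7 | 1-[2,4,6-trihydroxy-3-(3-methylbut-2-en-1-yl)phenyl]ethanone | CC(=O)c1c(O)cc(O)c(CC=C(C)C)c1O | intermediate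
8 | 1-[4,6-bis(tert-butyldimethylsilyloxy)-2-hydroxy-3-(3-methylbut-2-en-1-yl)phenyl]ethanone | CC(=O)c1c(O[Si](C)(C)C(C)(C)C)cc(O[Si](C)(C)C(C)(C)C)c(CC=C(C)C)c1O | intermediate
9 | disodium phenoxide enolate of 8 | [Na+].[Na+].C=C([O-])c1c(O[Si](C)(C)C(C)(C)C)cc(O[Si](C)(C)C(C)(C)C)c(CC=C(C)C)c1[O-] | intermediate
10 | 1-[4,6-bis(tert-butyldimethylsilyloxy)-2-hydroxy-3-(3-methylbut-2-en-1-yl)phenyl]-2-hydroxyethanone | OCC(=O)c1c(O[Si](C)(C)C(C)(C)C)cc(O[Si](C)(C)C(C)(C)C)c(CC=C(C)C)c1O | intermediate
11 | open mixed methyl acetal: 1-[4,6-bis(tert-butyldimethylsilyloxy)-2-hydroxy-3-(3-methylbut-2-en-1-yl)phenyl]-2-{methoxy[4-methoxy-3-(3-methylbut-2-en-1-yl)phenyl]methoxy}ethanone, racemic | COc1ccc(C(OC)OCC(=O)c2c(O[Si](C)(C)C(C)(C)C)cc(O[Si](C)(C)C(C)(C)C)c(CC=C(C)C)c2O)cc1CC=C(C)C | intermediate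
12 | rac-6,8-bis(tert-butyldimethylsilyloxy)-2-[4-methoxy-3-(3-methylbut-2-en-1-yl)phenyl]-9-(3-methylbut-2-en-1-yl)-4H-1,3-benzodioxepin-5-one (acetal carbon undefined) | COc1ccc(C2OCC(=O)c3c(O[Si](C)(C)C(C)(C)C)cc(O[Si](C)(C)C(C)(C)C)c(CC=C(C)C)c3O2)cc1CC=C(C)C | intermediate
13 | ring-opened aryloxycarbenium ion with 1,2-dihydroxyvinyl (enediol) side chain, as ion pair with the catalyst anion | COc1ccc(C=[O+]c2c(CC=C(C)C)c(O[Si](C)(C)C(C)(C)C)cc(O[Si](C)(C)C(C)(C)C)c2C(O)=CO)cc1CC=C(C)C | intermediate
14 | (2R,3R)-5,7-bis(tert-butyldimethylsilyloxy)-3-hydroxy-2-[4-methoxy-3-(3-methylbut-2-en-1-yl)phenyl]-8-(3-methylbut-2-en-1-yl)-2,3-dihydro-4H-chromen-4-one | COc1ccc([C@H]2Oc3c(CC=C(C)C)c(O[Si](C)(C)C(C)(C)C)cc(O[Si](C)(C)C(C)(C)C)c3C(=O)[C@@H]2O)cc1CC=C(C)C | intermediate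
15 | (2R,3R)-3,5,7-trihydroxy-2-[4-methoxy-3-(3-methylbut-2-en-1-yl)phenyl]-8-(3-methylbut-2-en-1-yl)-2,3-dihydro-4H-chromen-4-one | COc1ccc([C@H]2Oc3c(CC=C(C)C)c(O)cc(O)c3C(=O)[C@@H]2O)cc1CC=C(C)C | target

## Step count and risk

Total step count: 8. Longest linear sequence: 6 steps (6 to 15, steps 3 to 8); the ring B acetal 5 takes 2 steps and joins in step 6.

**Step 7 (key step, new method).**
- What may go wrong: failure to enter the carbon–carbon channel, with the ion pair only shuttling between acetal isomers or being hydrolysed by traces of water; closure outside the chiral pocket, giving poor facial selectivity; later re-ionisation of the product at C2 under the acid, eroding both centres; acid-induced cyclisation of the C8 prenyl group onto the transiently freed phenol.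
- Why: the productive ionisation is the less favoured of the two, and the cation is tethered to its nucleophile, so an uncatalysed closure is always available.
- Fallback by known chemistry, from 7 and 5, returning at 15: 7 would be protected at O4 and O6 with chloromethyl methyl ether and i-Pr2NEt, with the same site preference as in step 4, to give 1-[2-hydroxy-4,6-bis(methoxymethoxy)-3-(3-methylbut-2-en-1-yl)phenyl]ethanone F1. The remaining phenol would be allylated (allyl bromide, K2CO3, DMF) to the allyl ether F2. Acetal 5 would be hydrolysed (aqueous AcOH, THF) to 4-methoxy-3-(3-methylbut-2-en-1-yl)benzaldehyde F3. Claisen–Schmidt condensation of F2 and F3 (KOH, EtOH) should give the (E)-chalcone F4. Juliá–Colonna epoxidation (poly-L-leucine, urea–hydrogen peroxide, DBU, THF) attacks only the enone and is expected to give the (2R,3S)-epoxy ketone F5; poly-D-leucine is used if the sense proves opposite. Deallylation with Pd(PPh3)4 (zerovalent palladium) and morpholine would free the phenol epoxide F6. Under a trace of mild acid F6 should open the epoxide 6-endo at the benzylic carbon with inversion to the (2R,3R)-bis(methoxymethyl) dihydroflavonol F7. HCl in MeOH at 40 °C would then give 15. This is longer and ends with an acid step next to the prenyl groups, which is why it is not the main route.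

**Step 6.**
- What may go wrong: stalling at the open acetal 11 or drifting to intermolecular acetals, and loss of the phenolic acetal on purification.
- Why: the phenol is chelated and hindered, and a mixed aryl alkyl acetal in a seven-membered ring is the least favoured member of the equilibrium.
- Fallback, from 10 and 5, returning at 12: a kinetic silyl-transfer acetalisation in place of the equilibrium exchange. 10 would be converted (TMSCl, imidazole, CH2Cl2) into its bis(trimethylsilyl) ether F8, 5 hydrolysed to the aldehyde F3, and the two combined with TMSOTf (2 mol %) in CH2Cl2 at −78 °C with a pyridine quench, the formation of hexamethyldisiloxane making the closure irreversible.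

**Step 5.**
- What may go wrong: over-oxidation of the primary hydroxy ketone through a second enolisation, addition of the enolate to the sulfonimine by-product, and silyl transfer from O6 to the enolate oxygen.
- Why: methyl ketone enolates are unhindered and the product is more acidic than the starting ketone.
- Fallback, from 8, returning at 10: a Rubottom oxidation. TMSOTf and Et3N would give the trimethylsilyl enol ether aryl trimethylsilyl ether F9. Dimethyldioxirane (1.0 equiv, acetone/CH2Cl2, −78 °C) should epoxidise the silyl enol ether well before the prenyl alkene to give the silyloxy epoxide F10, which rearranges by silyl shift to the bis(trimethylsilyl) compound F8. Citric acid in MeOH would then remove both trimethylsilyl groups and give 10. The point to watch is competing epoxidation of the prenyl group.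

**Step 4.**
- What may go wrong: silylation at the wrong ortho oxygen, which would lead to the 6-prenyl series after step 7.
- Why: the preference rests on steric and chelation differences between two similar phenols.
- Fallback, from 6, returning at 8 (it also by-passes step 3): a route in which the site is fixed by a sigmatropic shift. 6 would be bis-silylated (TBSCl, imidazole), which is unambiguous for the symmetric triol, to 1-[2,4-bis(tert-butyldimethylsilyloxy)-6-hydroxyphenyl]ethanone F11. The free phenol would be converted with tert-butyl 2-methylbut-3-en-2-yl carbonate and Pd(PPh3)4 (zerovalent palladium) in THF at 0 °C into the 1,1-dimethylallyl ether F12. An aromatic Claisen rearrangement (toluene, 100 °C) would move the group to the only free ortho carbon as a normal prenyl group and give 8.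

## Further compounds

F1 | step 7 | 1-[2-hydroxy-4,6-bis(methoxymethoxy)-3-(3-methylbut-2-en-1-yl)phenyl]ethanone | CC(=O)c1c(OCOC)cc(OCOC)c(CC=C(C)C)c1O
F2 | step 7 | 1-[2-(allyloxy)-4,6-bis(methoxymethoxy)-3-(3-methylbut-2-en-1-yl)phenyl]ethanone | CC(=O)c1c(OCOC)cc(OCOC)c(CC=C(C)C)c1OCC=C
F3 | step 7 | 4-methoxy-3-(3-methylbut-2-en-1-yl)benzaldehyde | COc1ccc(C=O)cc1CC=C(C)C
F4 | step 7 | (E)-1-[2-(allyloxy)-4,6-bis(methoxymethoxy)-3-(3-methylbut-2-en-1-yl)phenyl]-3-[4-methoxy-3-(3-methylbut-2-en-1-yl)phenyl]prop-2-en-1-one | COc1ccc(/C=C/C(=O)c2c(OCOC)cc(OCOC)c(CC=C(C)C)c2OCC=C)cc1CC=C(C)C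
F5 | step 7 | [2-(allyloxy)-4,6-bis(methoxymethoxy)-3-(3-methylbut-2-en-1-yl)phenyl]{(2R,3S)-3-[4-methoxy-3-(3-methylbut-2-en-1-yl)phenyl]oxiran-2-yl}methanone | COc1ccc([C@@H]2O[C@H]2C(=O)c3c(OCOC)cc(OCOC)c(CC=C(C)C)c3OCC=C)cc1CC=C(C)C
F6 | step 7 | [2-hydroxy-4,6-bis(methoxymethoxy)-3-(3-methylbut-2-en-1-yl)phenyl]{(2R,3S)-3-[4-methoxy-3-(3-methylbut-2-en-1-yl)phenyl]oxiran-2-yl}methanone | COc1ccc([C@@H]2O[C@H]2C(=O)c3c(OCOC)cc(OCOC)c(CC=C(C)C)c3O)cc1CC=C(C)C
F7 | step 7 | (2R,3R)-3-hydroxy-5,7-bis(methoxymethoxy)-2-[4-methoxy-3-(3-methylbut-2-en-1-yl)phenyl]-8-(3-methylbut-2-en-1-yl)-2,3-dihydro-4H-chromen-4-one | COc1ccc([C@H]2Oc3c(CC=C(C)C)c(OCOC)cc(OCOC)c3C(=O)[C@@H]2O)cc1CC=C(C)C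
F8 | step 6 | 1-[4,6-bis(tert-butyldimethylsilyloxy)-3-(3-methylbut-2-en-1-yl)-2-(trimethylsilyloxy)phenyl]-2-(trimethylsilyloxy)ethanone | C[Si](C)(C)OCC(=O)c1c(O[Si](C)(C)C(C)(C)C)cc(O[Si](C)(C)C(C)(C)C)c(CC=C(C)C)c1O[Si](C)(C)C
F9 | step 5 | 1-[4,6-bis(tert-butyldimethylsilyloxy)-3-(3-methylbut-2-en-1-yl)-2-(trimethylsilyloxy)phenyl]-1-(trimethylsilyloxy)ethene | C=C(O[Si](C)(C)C)c1c(O[Si](C)(C)C(C)(C)C)cc(O[Si](C)(C)C(C)(C)C)c(CC=C(C)C)c1O[Si](C)(C)C
F10 | step 5 | 2-[4,6-bis(tert-butyldimethylsilyloxy)-3-(3-methylbut-2-en-1-yl)-2-(trimethylsilyloxy)phenyl]-2-(trimethylsilyloxy)oxirane, racemic | C[Si](C)(C)OC1(CO1)c1c(O[Si](C)(C)C(C)(C)C)cc(O[Si](C)(C)C(C)(C)C)c(CC=C(C)C)c1O[Si](C)(C)C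
F11 | step 4 | 1-[2,4-bis(tert-butyldimethylsilyloxy)-6-hydroxyphenyl]ethanone | CC(=O)c1c(O)cc(O[Si](C)(C)C(C)(C)C)cc1O[Si](C)(C)C(C)(C)C
F12 | step 4 | 1-[2,4-bis(tert-butyldimethylsilyloxy)-6-(2-methylbut-3-en-2-yloxy)phenyl]ethanone | CC(=O)c1c(OC(C)(C)C=C)cc(O[Si](C)(C)C(C)(C)C)cc1O[Si](C)(C)C(C)(C)C
A1 | alternative 1 | (2R,3R)-5,7-bis(methoxymethoxy)-2-[4-methoxy-3-(3-methylbut-2-en-1-yl)phenyl]-8-(3-methylbut-2-en-1-yl)-3-(triethylsilyloxy)-2,3-dihydro-4H-chromen-4-one | COc1ccc([C@H]2Oc3c(CC=C(C)C)c(OCOC)cc(OCOC)c3C(=O)[C@@H]2O[Si](CC)(CC)CC)cc1CC=C(C)C
A2 | alternative 1 | rac-2-{3,5-bis(methoxymethoxy)-6-(3-methylbut-2-en-1-yl)-2-[(triethylsilyl)carbonyl]phenoxy}-2-[4-methoxy-3-(3-methylbut-2-en-1-yl)phenyl]acetaldehyde | COc1ccc(C(C=O)Oc2c(CC=C(C)C)c(OCOC)cc(OCOC)c2C(=O)[Si](CC)(CC)CC)cc1CC=C(C)C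
A3 | alternative 2 | (2R,3R,4S)-3,4-bis(tert-butyldimethylsilyloxy)-5,7-bis(methoxymethoxy)-2-[4-methoxy-3-(3-methylbut-2-en-1-yl)phenyl]-8-(3-methylbut-2-en-1-yl)chromane | COc1ccc([C@H]2Oc3c(CC=C(C)C)c(OCOC)cc(OCOC)c3[C@H](O[Si](C)(C)C(C)(C)C)[C@@H]2O[Si](C)(C)C(C)(C)C)cc1CC=C(C)C
A4 | alternative 2 | (1R,2R,3S)-3-[2-bromo-4,6-bis(methoxymethoxy)-3-(3-methylbut-2-en-1-yl)phenyl]-2,3-bis(tert-butyldimethylsilyloxy)-1-[4-methoxy-3-(3-methylbut-2-en-1-yl)phenyl]propan-1-ol | COc1ccc([C@@H](O)[C@@H](O[Si](C)(C)C(C)(C)C)[C@@H](O[Si](C)(C)C(C)(C)C)c2c(OCOC)cc(OCOC)c(CC=C(C)C)c2Br)cc1CC=C(C)C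
A5 | alternative 3 | (2R,3R)-3-(tert-butyldimethylsilyloxy)-5,7-dihydroxy-2-[4-methoxy-3-(3-methylbut-2-en-1-yl)phenyl]-8-(3-methylbut-2-en-1-yl)-2,3-dihydro-4H-chromen-4-one | COc1ccc([C@H]2Oc3c(CC=C(C)C)c(O)cc(O)c3C(=O)[C@@H]2O[Si](C)(C)C(C)(C)C)cc1CC=C(C)C
A6 | alternative 3 | methyl 4-{(2R,3R)-3-(tert-butyldimethylsilyloxy)-2-[4-methoxy-3-(3-methylbut-2-en-1-yl)phenyl]-4-oxo-3,4-dihydro-2H-pyran-6-yl}-7-methyl-3-oxooct-6-enoate (side-chain centre undefined) | COc1ccc([C@H]2OC(C(CC=C(C)C)C(=O)CC(=O)OC)=CC(=O)[C@@H]2O[Si](C)(C)C(C)(C)C)cc1CC=C(C)C
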